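## Structural features

Nardostachysin is an ester of two terpenoid halves: the primary C10 hydroxyl of an iridoid lactone is acylated by the carboxyl (C14') of a guaia-7',9'-dienoic acid. The iridoid half is a cis-fused cyclopenta[c]pyran-1-one: ring B is the δ-lactone C1–O2–C3–C4–C5–C9 with an exocyclic C4=C11 methylene, ring A is the cyclopentane C5–C6–C7–C8–C9, and the two share the C5–C9 bond. Ring A carries four contiguous stereocentres (5R, 9R, 8S, 7S): H-5 and H-9 are cis, the secondary C7 hydroxyl and the tertiary C8 hydroxyl are cis to each other and lie on the face of the ring B carbons, and C10 lies on the face of H-9. The acid half is a cis-fused hydroazulene whose cyclopentane has three contiguous all-cis centres (C1', C5' and the methyl-bearing C4'; 1'S,4'R,5'R) and whose seven-membered ring C holds the 7',9'-diene, with isopropyl on C7' and the carboxyl on C10'. Fragile points are the β-hydroxy lactone (retro-aldol, dehydration, epimerisation at C9), the allylic lactone C3–O bond beside the exocyclic alkene, an acyl group that can migrate among three neighbouring hydroxyls, and the conjugated dienoate. The real difficulty is the oxygenated ring A with its quaternary carbinol on the concave face, and an absolute configuration that rests on C5 alone once C1 and C4 are trigonal; the all-cis cyclopentane of the acid is a second, independent problem. The key step uses the fact that C7 lies between C6 and C8 while C5–C9 is the shared bond: an alkyne (C8≡C9), a vinyl group (C5=C6) and carbon monoxide (C7) give a cyclopentenone (ring A) fused to the pyran (ring B) in one operation.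

## Logic of the disconnections

42 from 41: no skeletal bond is cut; the two C–O bonds of an isopropylidene ketal on O7 and O8 are removed. The ketal keeps the cis-diol silent during oxidation, methylenation and acylation. The demand is a hydrolysis mild enough for the exocyclic alkene, the lactone and the ester.

41 from 22 and 39: the ester bond O10–C14' is cut. This separates the molecule into its two halves with independent stereochemistry. The demand is acylation of a neopentyl-type primary alcohol, met by making it the only free hydroxyl in 22.

22 back to 18 (via 21, 20, 19): the C4=C11 bond is cut to a ketone and the ketone traced to a C4 ether. The oxygen stands in for the methylene so that no second alkene competes in the annulation, and it gives C4 a stereocentre to steer C5. The demand is a non-basic methylenation of an α-acyloxy ketone.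

18 back to 16 (via 17): the C9–H bond and the C8 hydroxyl are traced to a C8–C9 epoxide α,β to the lactone. This replaces the β-hydroxy lactone by a function that can be set by a neighbouring hydroxyl. The demand is cleavage of the C9–O bond only and protonation of C9 on the face of H-5.

16 back to 13 (via 15): the lactone carbonyl is traced to an acetal at C1, cutting the exocyclic C1–O bond. The acetal keeps the C8=C9 alkene electron-rich for the directed epoxidation. The demand is release of the lactol without acid, because the epoxide is adjacent.

13 back to 11 (via 12): the two epoxide C–O bonds and the C7–H bond are cut. This leaves a cyclopentenone, in which C7, C8 and C9 are trigonal and C5 is the only ring stereocentre. The demand is hydride delivery anti to ring B and oxygen delivery from the C7 hydroxyl.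

11 to 9: C5–C9, C6–C7 and C7–C8 are cut. Two rings and one carbonyl carbon are removed, leaving an acyclic 1,7-enyne and carbon monoxide. The demand is facial control at C5 by the C4 ether, with no opposing influence from C1.

9 to 8 and two molecules of 4: both C1–O bonds are cut. A symmetrical acetal needs no statistical exchange and has no stereocentre at C1. The demand is only exhaustive acetalisation under acid that spares the benzyl-type ethers.

4 to 1 and 2 (via 3); 8 to 5 (via 6): the secondary ether is traced through a cyclic benzylidene-type acetal to the chiral diol, and the C1–C9 bond to formylation of an acetylide. Both are standard; the demand is regioselective reductive opening to the secondary ether.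

39 back to 35 (via 38, 36): the C9'=C10' alkene is traced to a β-hydroxy ester and the C7'=C8' alkene is cut by retro-metathesis. This opens ring C to a cyclopentane with two side chains. The demand is closure of a seven-membered trisubstituted alkene.

35 back to 29 (via 33, 31, 30): C9'–C10' is cut (aldol with a three-carbon enal) and C6'–C7' is cut (sp3–sp2 coupling). This leaves an all-cis cyclopentane diester with differentiated esters. The demand is that alkenes enter only after the hydrogenation.

29 back to 23 (via 28, 27, 26, 25): the C1'–H and C5'–H bonds are cut (hydrogenation anti to the methyl group), then C1'–C10' (cross-coupling at an enol triflate), then a ring contraction and an alkene cleavage lead to a monoterpene ketone. One pool stereocentre (C4') controls the other two. The demand is clean facial selectivity on a tetrasubstituted alkene.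

## Other disconnections considered

Alternative 1: The cut is at the ester carbon, C10'–C14' and C14'–O at once. The forward step is a palladium-catalysed carbonylative coupling (Pd(OAc)2, 1,3-bis(diphenylphosphino)propane, Et3N, CO) of the dienyl triflate A2 with alcohol 22, and it would give A1, which is identical with 41.
- In its favour: it is more convergent at the junction than the chosen plan. The carboxyl carbon is introduced and esterified in one step, so separate carboxyl installation, ester cleavage and acid activation disappear. On step economy for the acid half it is the better plan.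
- Against it here: A2 must be made regioselectively from the ring C enone A3 by γ-deprotonation, in competition with deprotonation at the ring-fusion carbon C1', which would also endanger that stereocentre. Alcohol 22 is a slow, neopentyl-type nucleophile for an acyl-palladium species and would be needed in excess. Most seriously, 22 contains an allylic carboxylate (the lactone C3–O bond beside the exocyclic alkene) that zerovalent palladium can ionise.
- Comparison: the mechanism (oxidative addition, CO insertion, alcoholysis) is unrelated to the cobalt annulation and does not help with rings A and B, so it competes only with the last two steps of the chosen plan. Both plans pass through the same ketal.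

Alternative 2: The cut is C7–C8. The forward step is a SmI2 pinacol coupling of the aldehyde and ketone carbons of the keto aldehyde A5, closing ring A onto a preformed lactone to give A4.
- In its favour: the cis-diol arises directly from a chelated samarium diolate in a five-membered ring. For installing the two hydroxyls it is shorter than the chosen reduction, epoxidation and reductive opening, and it keeps the exocyclic methylene, so no C4 surrogate is needed. On these points it is the better plan.
- Against it here: A5 is a β-keto lactone, largely enolised and configurationally labile at C9. Its ketone carries an α-silyloxy group that SmI2 can cleave reductively. Three stereocentres (C7, C8 and in effect C9) must follow from C5 alone in a radical coupling, and A5 still needs ring B and C5 from elsewhere.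
- Comparison: it forms one ring and one bond where the chosen step forms two rings and three bonds and sets C5. The chosen plan reaches the same diol pattern by hydroxyl-directed steps whose facial sense is easier to argue.

Alternative 3: The cut is C8'–C9' and C9'–C10' of the acid half. The forward step is a one-carbon zinc-carbenoid insertion (EtZnCH2I from Et2Zn and CH2I2) into the cis-hydrindanone β-keto ester A7, followed by iodine and DBU in the same flask, to give the ene-keto ester A6.
- In its favour: ring C and the C9'=C10' enoate form in one flask without dilute metathesis. Counted from A7 it is equal to or shorter than the aldol, metathesis and elimination steps of the chosen plan.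
- Against it here: A7 needs a cis-hydrindanone that already holds the all-cis methyl and an isopropyl group, a harder precursor than the monocyclic diester 29. A6 has a surplus ketone at C8' that must be transposed into the C7'=C8' alkene by reduction and a regioselective dehydration. The ring-fusion carbon next to the β-keto ester is exposed to enolate chemistry.
- Comparison: the mechanism (zinc enolate, cyclopropanation, fragmentation) fixes the enoate but not the second alkene, whereas metathesis fixes C7'=C8' by construction. The alternative concerns only the acid and would still need the annulation for rings A and B.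

Key step: step 6

## Assumptions and corrections (remarks on the chemistry)

- Locants C1–C11 are those of the iridoid half (C1 lactone carbonyl, O2, C3, C4 with C11, ring A C5–C9, C10 on C8). Primed locants are guaiane locants of the acid (C1', C5' ring fusion, C15' methyl on C4', isopropyl on C7', C14' carboxyl on C10').
- Stereochemical check: the (S) centre of 1 becomes C4; with the C4 ether cis to H-5 the ring-fusion carbon is (5R), as in 42. (R)-Pulegone supplies (4'R).
- Correction 1: an epimeric mixture at the acetal carbon is not harmless. C1 is propargylic and would direct the ring fusion at least as strongly as the allylic C4 ether. Because C1 and C4 both lose their stereogenicity later, C5 diastereomers would end as enantiomers. The precursor is therefore the symmetrical acetal 9, in which C1 is not a stereocentre.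
- Correction 2: an alkyl acetal beside the C8–C9 epoxide cannot be hydrolysed by acid without opening the epoxide. The spectator alkoxy group of 9 is a but-3-enyl-type ether that is released by oxidative cleavage and β-elimination.
- Correction 3: epoxidation syn to the C7 hydroxyl puts the epoxide on the face of C4, so the epoxide is trans-fused at C5–C9. The cis ring fusion arises only when C9 is protonated after reductive opening.
- Correction 4: the C7 hydroxyl must remain an alcohol during the reductive opening and must be masked before C4 is oxidised; the 7,8-diol is carried as an isopropylidene ketal.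
- (2-tert-Butoxy-2-oxoethyl)zinc bromide and 2-bromo-3-methylbut-1-ene are taken as catalogue reagents.

## Steps

Step 1
Reactants: 1 (S)-but-3-ene-1,2-diol; 2 4-methoxybenzaldehyde
Product: 3 (4S)-2-(4-methoxyphenyl)-4-vinyl-1,3-dioxolane (both C2 epimers)
Conditions: PPTS (cat.), toluene, reflux, Dean–Stark
Reagents that add atoms: none
Why: Acid-catalysed acetalisation of the 1,2-diol with azeotropic removal of water gives the five-membered 4-methoxybenzylidene acetal; the allylic stereocentre is not involved.

Step 2
Reactants: 3 (4S)-2-(4-methoxyphenyl)-4-vinyl-1,3-dioxolane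
Product: 4 (2S)-2-[(4-methoxybenzyl)oxy]but-3-en-1-ol
Conditions: DIBAL-H, CH2Cl2, −78 → 0 °C; aq. Rochelle salt
Reagents that add atoms: none
Why: Reductive acetal opening: aluminium binds the less hindered oxygen on CH2, that C–O bond breaks and hydride goes to the oxocarbenium carbon, so the 4-methoxybenzyl group stays on the secondary oxygen (known regiochemistry for acetals of terminal 1,2-diols); C2 keeps its (S) configuration.

Step 3
Reactants: 5 prop-2-yn-1-ol
Product: 6 tert-butyldimethyl(prop-2-yn-1-yloxy)silane
Conditions: TBSCl, imidazole, CH2Cl2, 0 °C → rt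
Reagents that add atoms: tert-butyldimethylsilyl chloride, CC(C)(C)[Si](C)(C)Cl
Why: Standard silylation of a primary alcohol; the silyl ether tolerates the acetylide, cobalt, hydride and samarium chemistry that follows and is removed by fluoride near the end.

Step 4
Reactants: 6 tert-butyldimethyl(prop-2-yn-1-yloxy)silane
Product: 8 4-[(tert-butyldimethylsilyl)oxy]but-2-ynal, via lithium acetylide 7 (not isolated)
Conditions: n-BuLi, THF, −78 °C; DMF, −78 → 0 °C; inverse quench into aq. KH2PO4
Reagents that add atoms: N,N-dimethylformamide, CN(C)C=O
Why: Deprotonation of the terminal alkyne and formylation of the acetylide with DMF; the hemiaminal salt is hydrolysed by inverse quench into phosphate buffer so that liberated dimethylamine cannot add to the ynal.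

Step 5
Reactants: 8 4-[(tert-butyldimethylsilyl)oxy]but-2-ynal; 4 (2S)-2-[(4-methoxybenzyl)oxy]but-3-en-1-ol (2.1 equiv)
Product: 9 4-[(tert-butyldimethylsilyl)oxy]-1,1-bis{[(2S)-2-(4-methoxybenzyloxy)but-3-en-1-yl]oxy}but-2-yne
Conditions: PPTS (10 mol%), benzene, reflux, Dean–Stark with 4 Å MS
Reagents that add atoms: none
Why: Acid-catalysed acetalisation driven to completion by removal of water; because both alkoxy groups come from 4, no statistical mixed-acetal exchange is needed and C1 is not a stereocentre; PPTS spares the 4-methoxybenzyl and silyl ethers.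

Step 6
Reactants: 9 4-[(tert-butyldimethylsilyl)oxy]-1,1-bis{[(2S)-2-(4-methoxybenzyloxy)but-3-en-1-yl]oxy}but-2-yne
Product: 11 (4S,5R)-bicyclic enone acetal (C7 ketone; C8=C9; C8 bears CH2OTBS; C4 bears OPMB; C1 bears the (2S)-2-(4-methoxybenzyloxy)but-3-enyloxy group; H-5 and the C1 and C4 oxygens on one face), via hexacarbonyldicobalt alkyne complex 10 (not isolated)
Conditions: Co2(CO)8 (1.1 equiv), CH2Cl2, rt; then Me3NO (anhydrous, 8 equiv), 4 Å MS, CH2Cl2, 0 °C → rt
Reagents that add atoms: octacarbonyldicobalt, [C-]#[O+].[C-]#[O+].[C-]#[O+].[C-]#[O+].[C-]#[O+].[C-]#[O+].[C-]#[O+].[C-]#[O+].[Co].[Co] (supplies the carbon monoxide, [C-]#[O+], that becomes C7=O)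
Why: The alkyne of 9 is bound as the Co2(CO)6 complex 10; the amine N-oxide removes one CO as CO2, the vinyl group of one arm coordinates and inserts into a Co–C9 bond (forming C5–C9 and a cobaltacyclopentene), CO inserts into the Co–C6 bond (C6–C7) and reductive elimination joins C7 to C8 and releases the enone. This is an intramolecular Pauson–Khand (2+2+1) cycloaddition of an oxygen-tethered 1,7-enyne, a known class that is less general than 1,6-enynes; the doubly oxygenated C1 helps by compressing the tether angle. Ring B closes as the six-membered tether ring in the insertion step (chair-like), and ring A closes as the five-membered (2+2+1) ring on reductive elimination. C5 is the stereocentre that matters: it is set in the insertion step by the allylic C4 ether, which is expected to lie exo (pseudo-equatorial, cis to H-5), the sense that maps the (S) centre of 1 onto (5R). C1 becomes stereogenic only now; because the two arms of 9 are identical and diastereotopic, the substrate can always use the arm that places the exocyclic alkoxy group exo as well, so the propargylic centre cannot oppose C4 as it would in an epimeric mixed acetal. Regiochemistry is fixed by the tether, with the carbonyl next to the former alkyne carbon C8 that carries C10. Because C1 and C4 are both erased later, any C5 diastereomer has to be removed here by chromatography while C4 is still stereogenic.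

Step 7
Reactants: 11 bicyclic enone acetal
Product: 12 allylic alcohol (C7–OH anti to H-5; otherwise as 11)
Conditions: NaBH4, CeCl3·7H2O, MeOH/CH2Cl2, −78 °C
Reagents that add atoms: none
Why: Luche 1,2-reduction of the cyclopentenone; hydride is expected on the less hindered face syn to H-5 (ring B is tilted to the other face), which puts the C7 hydroxyl anti to H-5 as in 42; cerium suppresses conjugate reduction.

Step 8
Reactants: 12 allylic alcohol
Product: 13 8,9-epoxy alcohol (epoxide oxygen cis to C7–OH; otherwise as 12)
Conditions: VO(acac)2 (5 mol%), t-BuOOH (decane), CH2Cl2, 0 °C → rt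
Reagents that add atoms: tert-butyl hydroperoxide, CC(C)(C)OO
Why: Vanadium-catalysed hydroxyl-directed epoxidation: the vanadate ester of the C7 alcohol delivers oxygen to the tetrasubstituted C8=C9 alkene on its own face, fixing the C8–O bond cis to C7–OH; the acetal keeps the alkene electron-rich and the undirected vinyl group of the spectator arm stays intact; the epoxide is trans-fused to ring B at this stage.

Step 9
Reactants: 13 8,9-epoxy alcohol
Product: 15 epoxy lactol (C1–OH, both anomers; C4 OPMB, C7–OH, C10 OTBS), via arm aldehyde 14 (not isolated)
Conditions: OsO4 (2 mol%), NaIO4, 2,6-lutidine, dioxane/H2O, rt; then Et3N, CH2Cl2, rt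
Reagents that add atoms: none
Why: Lemieux–Johnson cleavage of the only alkene turns the spectator arm into a β-alkoxy aldehyde, which loses the anomeric oxygen by amine-induced β-elimination (retro-oxa-Michael), the known way of removing but-3-enyl-type ethers; the lactol is released without acid, which the neighbouring epoxide would not tolerate.

Step 10
Reactants: 15 epoxy lactol
Product: 16 α,β-epoxy δ-lactone (C1 lactone; C8–C9 epoxide; C7–OH free)
Conditions: TEMPO (10 mol%), PhI(OAc)2, CH2Cl2, rt
Reagents that add atoms: none
Why: Oxoammonium oxidation converts lactols to lactones much faster than it oxidises a hindered secondary alcohol, so C7–OH survives; C9 is fully substituted, so nothing next to the new carbonyl can epimerise.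

Step 11
Reactants: 16 α,β-epoxy δ-lactone
Product: 17 cis-fused 7,8-dihydroxy lactone (H-9 cis to H-5; C7–OH and C8–OH cis and on the face of ring B; C4 OPMB; C10 OTBS)
Conditions: SmI2 (3 equiv), HMPA, Me2NCH2CH2OH, THF, −40 → 0 °C
Reagents that add atoms: none
Why: Single-electron reduction of the α,β-epoxy lactone cleaves the C9–O bond α to the carbonyl and keeps the C8–O bond, giving a samarium enolate and the tertiary C8 alkoxide; protonation at C9 is expected syn to H-5 (kinetic protonation of ring-fusion enolates gives the cis-fused bicycle), which closes the cis ring fusion; C7 is an alcohol here so that the lactone, not a ketone, activates the epoxide.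

Step 12
Reactants: 17 cis-fused 7,8-dihydroxy lactone
Product: 18 7,8-O-isopropylidene lactone (C4 OPMB; C10 OTBS)
Conditions: Me2C(OMe)2, PPTS (cat.), CH2Cl2, rt
Reagents that add atoms: 2,2-dimethoxypropane, COC(C)(C)OC
Why: Acid-catalysed ketal exchange; the cis 7,8-diol on the cyclopentane closes a fused dioxolane, which blocks retro-aldol cleavage and β-elimination of the β-hydroxy lactone and leaves C4 and C10 as the only oxygens still to be changed.

Step 13
Reactants: 18 7,8-O-isopropylidene lactone
Product: 19 C4 alcohol (ketal and C10 OTBS retained)
Conditions: DDQ, CH2Cl2/pH 7 buffer, 0 °C → rt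
Reagents that add atoms: none
Why: Oxidative cleavage of the 4-methoxybenzyl ether through the benzylic oxocarbenium ion and hydrolysis; lactone, ketal and silyl ether are inert to DDQ under buffered conditions.

Step 14
Reactants: 19 C4 alcohol
Product: 20 C4 ketone (5R,9R cis-fused keto lactone; ketal and C10 OTBS retained)
Conditions: Dess–Martin periodinane, NaHCO3, CH2Cl2, 0 °C → rt
Reagents that add atoms: none
Why: Dess–Martin oxidation of the secondary alcohol under buffered, non-basic conditions keeps the cis fusion at C5 (now α to a ketone) and the α-acyloxy ketone intact; the C4 stereocentre, no longer needed, disappears.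

Step 15
Reactants: 20 C4 ketone
Product: 21 4-methylidene lactone (C4=C11; ketal and C10 OTBS retained)
Conditions: Zn, CH2Br2, TiCl4 (pre-formed reagent), THF/CH2Cl2, 0 °C → rt
Reagents that add atoms: dibromomethane, BrCBr
Why: Takai–Lombardo methylenation: the gem-dimetallic CH2 reagent adds to the ketone and eliminates metal oxide; it is non-basic, so the enolisable α-acyloxy ketone is not deprotonated and C5 and C9 are not epimerised, and it does not attack lactones.

Step 16
Reactants: 21 4-methylidene lactone
Product: 22 primary alcohol (C10–OH free; 7,8-ketal; C4=C11)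
Conditions: HF·pyridine, pyridine, THF, 0 °C → rt
Reagents that add atoms: none
Why: Fluoride cleavage of the primary silyl ether; pyridine buffering protects the ketal and the allylic lactone; C10–OH becomes the only free hydroxyl.

Step 17
Reactants: 23 (R)-(+)-pulegone
Product: 25 methyl (5R)-5-methyl-2-(propan-2-ylidene)cyclopentane-1-carboxylate (both C1 epimers), via pulegone dibromide 24 (not isolated)
Conditions: Br2, NaHCO3, Et2O, −10 °C; then NaOMe, MeOH, reflux
Reagents that add atoms: sodium methoxide, [Na+].[O-]C
Why: Bromine adds to the exocyclic alkene and methoxide then effects the Favorskii ring contraction (cyclopropanone formation and opening, with loss of the second bromide regenerating the isopropylidene group); the methyl-bearing centre is not involved and keeps the (R) configuration that becomes C4'.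

Step 18
Reactants: 25 methyl (5R)-5-methyl-2-(propan-2-ylidene)cyclopentane-1-carboxylate
Product: 26 methyl (5R)-5-methyl-2-oxocyclopentane-1-carboxylate (C1 epimers and enol)
Conditions: O3, CH2Cl2/MeOH, −78 °C; Me2S, −78 °C → rt
Reagents that add atoms: ozone, [O-][O+]=O
Why: Ozonolysis of the tetrasubstituted isopropylidene alkene with reductive work-up gives the β-keto ester and acetone; the methyl-bearing centre is untouched.

Step 19
Reactants: 26 methyl (5R)-5-methyl-2-oxocyclopentane-1-carboxylate
Product: 27 methyl (5R)-5-methyl-2-{[(trifluoromethyl)sulfonyl]oxy}cyclopent-1-ene-1-carboxylate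
Conditions: Tf2O, i-Pr2NEt, CH2Cl2, −78 °C
Reagents that add atoms: trifluoromethanesulfonic anhydride, O=S(=O)(OS(=O)(=O)C(F)(F)F)C(F)(F)F
Why: O-Triflation of the enolised β-keto ester fixes the C1'=C5' alkene between the ester-bearing carbon and the carbon that will receive C10'; standard enol triflate formation.

Step 20
Reactants: 27 methyl (5R)-5-methyl-2-{[(trifluoromethyl)sulfonyl]oxy}cyclopent-1-ene-1-carboxylate
Product: 28 methyl (5R)-2-(2-tert-butoxy-2-oxoethyl)-5-methylcyclopent-1-ene-1-carboxylate
Conditions: BrZnCH2CO2t-Bu, Pd2(dba)3 (2.5 mol%), XPhos (10 mol%), THF, 50 °C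
Reagents that add atoms: (2-tert-butoxy-2-oxoethyl)zinc bromide, CC(C)(C)OC(=O)C[Zn]Br
Why: Negishi cross-coupling of the electron-poor enol triflate with the Reformatsky zinc enolate (oxidative addition to zerovalent palladium, transmetallation, reductive elimination) forms C1'–C10'; the tert-butyl ester allows the two carboxyl groups to be told apart later.

Step 21
Reactants: 28 methyl (5R)-2-(2-tert-butoxy-2-oxoethyl)-5-methylcyclopent-1-ene-1-carboxylate
Product: 29 methyl (1R,2R,5R)-2-(2-tert-butoxy-2-oxoethyl)-5-methylcyclopentane-1-carboxylate (all-cis)
Conditions: H2 (20 bar), 5% Rh/Al2O3, EtOAc, rt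
Reagents that add atoms: none
Why: Heterogeneous syn-hydrogenation of the tetrasubstituted enoate from the face opposite the adjacent methyl group delivers both hydrogens cis to H-4', so methyl, ester and acetate chain end all-cis (C1' and C5' set by the resident C4' centre); rhodium limits double-bond migration and no base is present to epimerise the ester-bearing carbon.

Step 22
Reactants: 29 methyl (1R,2R,5R)-2-(2-tert-butoxy-2-oxoethyl)-5-methylcyclopentane-1-carboxylate
Product: 30 tert-butyl 2-[all-cis-2-(hydroxymethyl)-3-methylcyclopentyl]acetate (configuration as in 29)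
Conditions: LiBH4, THF, 0 → 40 °C
Reagents that add atoms: none
Why: LiBH4 reduces methyl esters but not tert-butyl esters; the conditions do not epimerise the α-carbon before it is reduced, and the bulky tert-butyl ester resists lactonisation at this temperature.

Step 23
Reactants: 30 tert-butyl 2-[all-cis-2-(hydroxymethyl)-3-methylcyclopentyl]acetate
Product: 31 tert-butyl 2-[all-cis-2-(iodomethyl)-3-methylcyclopentyl]acetate
Conditions: I2, PPh3, imidazole, CH2Cl2, 0 °C → rt
Reagents that add atoms: iodine, II
Why: Appel-type iodination of the primary alcohol through the alkoxyphosphonium salt, with no change at the ring stereocentres.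

Step 24
Reactants: 31 tert-butyl 2-[all-cis-2-(iodomethyl)-3-methylcyclopentyl]acetate
Product: 33 tert-butyl 2-[all-cis-3-methyl-2-(3-methyl-2-methylidenebutyl)cyclopentyl]acetate, via alkylzinc iodide 32 (not isolated)
Conditions: Zn dust, LiCl, THF, 40 °C; then CH2=C(Br)CH(CH3)2, Pd(OAc)2 (2 mol%), SPhos (4 mol%), THF, rt → 40 °C
Reagents that add atoms: 2-bromo-3-methylbut-1-ene, C=C(Br)C(C)C
Why: Zinc inserts into the primary C–I bond (LiCl-assisted) to give an ester-tolerant alkylzinc, which undergoes Negishi sp3–sp2 coupling with the alkenyl bromide to form C6'–C7'; the 1,1-disubstituted alkene enters only after the hydrogenation.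

Step 25
Reactants: 33 tert-butyl 2-[all-cis-3-methyl-2-(3-methyl-2-methylidenebutyl)cyclopentyl]acetate
Product: 35 tert-butyl 3-hydroxy-2-[all-cis-3-methyl-2-(3-methyl-2-methylidenebutyl)cyclopentyl]pent-4-enoate (diastereomers at C9' and C10'), via lithium enolate 34 (not isolated)
Conditions: LDA, THF, −78 °C; acrolein, −78 °C; aq. NH4Cl
Reagents that add atoms: acrolein, C=CC=O
Why: Kinetic lithium enolate formation of the tert-butyl ester and 1,2-aldol addition to acrolein at −78 °C form C9'–C10'; the two new centres are removed later, so the diastereomer mixture is used as such.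

Step 26
Reactants: 35 tert-butyl 3-hydroxy-2-[all-cis-3-methyl-2-(3-methyl-2-methylidenebutyl)cyclopentyl]pent-4-enoate
Product: 36 tert-butyl (1'S,4'R,5'R)-9'-hydroxyguai-7'-en-14'-oate (diastereomers at C9' and C10')
Conditions: second-generation Hoveyda–Grubbs catalyst (H2IMes)Cl2Ru=CH(C6H4-2-OiPr) (5–10 mol%), toluene (2 mM), 80 °C
Reagents that add atoms: none
Why: Ring-closing metathesis between the vinyl carbinol (initiation site) and the 1,1-disubstituted alkene closes the seven-membered ring C with the trisubstituted C7'=C8' alkene fixed in position and releases ethene; the cis side chains favour closure and high dilution suppresses dimers.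

Step 27
Reactants: 36 tert-butyl 9'-hydroxyguai-7'-en-14'-oate
Product: 38 tert-butyl (1'S,4'R,5'R)-guaia-7',9'-dien-14'-oate, via mesylate 37 (not isolated)
Conditions: MsCl, Et3N, CH2Cl2, 0 °C; then DBU, rt
Reagents that add atoms: none
Why: Mesylation of the allylic alcohol and E1cB elimination through the ester enolate give the C9'=C10' alkene in conjugation with the ester and with C7'=C8'; only H-10' is acidic, so the diene position is unambiguous and C1' is not deprotonated.

Step 28
Reactants: 38 tert-butyl (1'S,4'R,5'R)-guaia-7',9'-dien-14'-oate
Product: 39 (1'S,4'R,5'R)-guaia-7',9'-dien-14'-oic acid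
Conditions: CF3CO2H/CH2Cl2 (1:4), 0 °C
Reagents that add atoms: none
Why: Acidolysis of the tert-butyl ester with loss of isobutene, under conditions that the electron-poor diene should tolerate.

Step 29
Reactants: 39 (1'S,4'R,5'R)-guaia-7',9'-dien-14'-oic acid; 22 primary alcohol
Product: 41 nardostachysin 7,8-acetonide, via mixed anhydride 40 (not isolated)
Conditions: 2,4,6-Cl3C6H2COCl, Et3N, THF, rt; then 22, DMAP, toluene, rt → 40 °C
Reagents that add atoms: none
Why: Yamaguchi esterification: DMAP attacks the mixed anhydride at the less hindered dienoyl carbonyl and the acylpyridinium acylates the neopentyl-type primary C10 alcohol, the only free hydroxyl of 22; the substrate sees no base stronger than Et3N and DMAP.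

Step 30
Reactants: 41 nardostachysin 7,8-acetonide
Product: 42 nardostachysin
Conditions: AcOH/H2O (4:1), 45 °C
Reagents that add atoms: none
Why: Mild aqueous acid hydrolysis of the isopropylidene ketal liberates the cis-7,8-diol; weak acid is chosen to avoid migration of the exocyclic alkene, lactone opening and acyl migration.

## Compound list

1 | (S)-but-3-ene-1,2-diol | C=C[C@H](O)CO | starting material
2 | 4-methoxybenzaldehyde | COc1ccc(C=O)cc1 | starting material
3 | (4S)-2-(4-methoxyphenyl)-4-vinyl-1,3-dioxolane (both C2 epimers) | C=C[C@H]1COC(c2ccc(OC)cc2)O1 | intermediate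
4 | (2S)-2-[(4-methoxybenzyl)oxy]but-3-en-1-ol | C=C[C@H](OCc1ccc(OC)cc1)CO | intermediate
5 | prop-2-yn-1-ol | C#CCO | starting material
6 | tert-butyldimethyl(prop-2-yn-1-yloxy)silane | C#CCO[Si](C)(C)C(C)(C)C | intermediate
7 | lithium 3-[(tert-butyldimethylsilyl)oxy]prop-1-yn-1-ide | [Li]C#CCO[Si](C)(C)C(C)(C)C | intermediate (not isolated)
8 | 4-[(tert-butyldimethylsilyl)oxy]but-2-ynal | O=CC#CCO[Si](C)(C)C(C)(C)C | intermediate
9 | 4-[(tert-butyldimethylsilyl)oxy]-1,1-bis{[(2S)-2-(4-methoxybenzyloxy)but-3-en-1-yl]oxy}but-2-yne (key-step precursor) | C=C[C@H](OCc1ccc(OC)cc1)COC(OC[C@@H](OCc1ccc(OC)cc1)C=C)C#CCO[Si](C)(C)C(C)(C)C | intermediate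
10 | hexacarbonyldicobalt complex of the alkyne of 9 | O=C=[Co]12(=C=O)(=C=O)[Co]3(=C=O)(=C=O)(=C=O)C1(C(OC[C@@H](OCc4ccc(OC)cc4)C=C)OC[C@@H](OCc4ccc(OC)cc4)C=C)C23CO[Si](C)(C)C(C)(C)C | intermediate (not isolated)
11 | (4S,5R)-bicyclic enone acetal: C7 ketone, C8=C9, 8-CH2OTBS, 4-OPMB, 1-O-[(2S)-2-(4-methoxybenzyloxy)but-3-enyl]; H-5 and the C1 and C4 oxygens cis (key-step product) | COc1ccc(CO[C@@H]2CO[C@H](OC[C@@H](OCc4ccc(OC)cc4)C=C)C3=C(CO[Si](C)(C)C(C)(C)C)C(=O)C[C@H]32)cc1 | intermediate
12 | allylic alcohol from 11, C7–OH anti to H-5 | COc1ccc(CO[C@@H]2CO[C@H](OC[C@@H](OCc4ccc(OC)cc4)C=C)C3=C(CO[Si](C)(C)C(C)(C)C)[C@@H](O)C[C@H]32)cc1 | intermediate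
13 | 8,9-epoxy alcohol, epoxide cis to C7–OH | COc1ccc(CO[C@@H]2CO[C@H](OC[C@@H](OCc5ccc(OC)cc5)C=C)[C@]34O[C@@]3(CO[Si](C)(C)C(C)(C)C)[C@@H](O)C[C@H]42)cc1 | intermediate
14 | arm aldehyde: 13 with the spectator vinyl group cleaved to CHO | COc1ccc(CO[C@@H]2CO[C@H](OC[C@@H](OCc5ccc(OC)cc5)C=O)[C@]34O[C@@]3(CO[Si](C)(C)C(C)(C)C)[C@@H](O)C[C@H]42)cc1 | intermediate (not isolated)
15 | epoxy lactol (C1–OH, both anomers) | COc1ccc(CO[C@@H]2COC(O)[C@]34O[C@@]3(CO[Si](C)(C)C(C)(C)C)[C@@H](O)C[C@H]42)cc1 | intermediate
16 | α,β-epoxy δ-lactone with free C7–OH | COc1ccc(CO[C@@H]2COC(=O)[C@]34O[C@@]3(CO[Si](C)(C)C(C)(C)C)[C@@H](O)C[C@H]42)cc1 | intermediate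
17 | cis-fused 7,8-dihydroxy lactone (4-OPMB, 10-OTBS) | COc1ccc(CO[C@@H]2COC(=O)[C@H]3[C@](O)(CO[Si](C)(C)C(C)(C)C)[C@@H](O)C[C@H]32)cc1 | intermediate
18 | 7,8-O-isopropylidene lactone (4-OPMB, 10-OTBS) | COc1ccc(CO[C@@H]2COC(=O)[C@H]3[C@@]4(CO[Si](C)(C)C(C)(C)C)OC(C)(C)O[C@H]4C[C@H]32)cc1 | intermediate
19 | C4 alcohol (7,8-ketal, 10-OTBS) | O[C@@H]1COC(=O)[C@H]2[C@@]3(CO[Si](C)(C)C(C)(C)C)OC(C)(C)O[C@H]3C[C@H]21 | intermediate
20 | C4 ketone (7,8-ketal, 10-OTBS) | O=C1COC(=O)[C@H]2[C@@]3(CO[Si](C)(C)C(C)(C)C)OC(C)(C)O[C@H]3C[C@H]21 | intermediate
21 | 4-methylidene lactone (7,8-ketal, 10-OTBS) | C=C1COC(=O)[C@H]2[C@@]3(CO[Si](C)(C)C(C)(C)C)OC(C)(C)O[C@H]3C[C@H]21 | intermediate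
22 | primary alcohol: 4-methylidene lactone 7,8-ketal with free C10–OH | C=C1COC(=O)[C@H]2[C@@]3(CO)OC(C)(C)O[C@H]3C[C@H]21 | intermediate
23 | (R)-(+)-pulegone | C[C@@H]1CCC(=C(C)C)C(=O)C1 | starting material
24 | pulegone dibromide | C[C@@H]1CCC(Br)(C(C)(C)Br)C(=O)C1 | intermediate (not isolated)
25 | methyl (5R)-5-methyl-2-(propan-2-ylidene)cyclopentane-1-carboxylate | C[C@@H]1CCC(=C(C)C)C1C(=O)OC | intermediate
26 | methyl (5R)-5-methyl-2-oxocyclopentane-1-carboxylate | C[C@@H]1CCC(=O)C1C(=O)OC | intermediate
27 | methyl (5R)-5-methyl-2-{[(trifluoromethyl)sulfonyl]oxy}cyclopent-1-ene-1-carboxylate | C[C@@H]1CCC(OS(=O)(=O)C(F)(F)F)=C1C(=O)OC | intermediate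
28 | methyl (5R)-2-(2-tert-butoxy-2-oxoethyl)-5-methylcyclopent-1-ene-1-carboxylate | C[C@@H]1CCC(CC(=O)OC(C)(C)C)=C1C(=O)OC | intermediate
29 | methyl (1R,2R,5R)-2-(2-tert-butoxy-2-oxoethyl)-5-methylcyclopentane-1-carboxylate (all-cis) | COC(=O)[C@@H]1[C@H](C)CC[C@@H]1CC(=O)OC(C)(C)C | intermediate
30 | tert-butyl 2-[all-cis-2-(hydroxymethyl)-3-methylcyclopentyl]acetate | OC[C@@H]1[C@H](C)CC[C@@H]1CC(=O)OC(C)(C)C | intermediate
31 | tert-butyl 2-[all-cis-2-(iodomethyl)-3-methylcyclopentyl]acetate | IC[C@@H]1[C@H](C)CC[C@@H]1CC(=O)OC(C)(C)C | intermediate
32 | alkylzinc iodide from 31 | I[Zn]C[C@@H]1[C@H](C)CC[C@@H]1CC(=O)OC(C)(C)C | intermediate (not isolated)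
33 | tert-butyl 2-[all-cis-3-methyl-2-(3-methyl-2-methylidenebutyl)cyclopentyl]acetate | C=C(C(C)C)C[C@@H]1[C@H](C)CC[C@@H]1CC(=O)OC(C)(C)C | intermediate
34 | lithium enolate of 33 | C=C(C(C)C)C[C@@H]1[C@H](C)CC[C@@H]1C=C(O[Li])OC(C)(C)C | intermediate (not isolated)
35 | tert-butyl 3-hydroxy-2-[all-cis-3-methyl-2-(3-methyl-2-methylidenebutyl)cyclopentyl]pent-4-enoate | C=C(C(C)C)C[C@@H]1[C@H](C)CC[C@@H]1C(C(O)C=C)C(=O)OC(C)(C)C | intermediate
36 | tert-butyl (1'S,4'R,5'R)-9'-hydroxyguai-7'-en-14'-oate | CC(C)(C)OC(=O)C1C(O)C=C(C(C)C)C[C@@H]2[C@H](C)CC[C@H]12 | intermediate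
37 | 9'-mesylate of 36 | CC(C)(C)OC(=O)C1C(OS(C)(=O)=O)C=C(C(C)C)C[C@@H]2[C@H](C)CC[C@H]12 | intermediate (not isolated)
38 | tert-butyl (1'S,4'R,5'R)-guaia-7',9'-dien-14'-oate | CC(C)(C)OC(=O)C1=CC=C(C(C)C)C[C@@H]2[C@H](C)CC[C@H]12 | intermediate
39 | (1'S,4'R,5'R)-guaia-7',9'-dien-14'-oic acid | OC(=O)C1=CC=C(C(C)C)C[C@@H]2[C@H](C)CC[C@H]12 | intermediate
40 | mixed anhydride of 39 with 2,4,6-trichlorobenzoic acid | O=C(OC(=O)c1c(Cl)cc(Cl)cc1Cl)C1=CC=C(C(C)C)C[C@@H]2[C@H](C)CC[C@H]12 | intermediate (not isolated)
41 | nardostachysin 7,8-acetonide | C=C1COC(=O)[C@H]2[C@@]3(COC(=O)C4=CC=C(C(C)C)C[C@@H]5[C@H](C)CC[C@H]45)OC(C)(C)O[C@H]3C[C@H]21 | intermediate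
42 | nardostachysin | C=C1COC(=O)[C@@H]2[C@H]1C[C@H](O)[C@@]2(O)COC(=O)C1=CC=C(C(C)C)C[C@@H]2[C@H](C)CC[C@H]12 | target

## Step count and least certain steps

Total step count: 30. Longest linear sequence: 16 steps (1, 2, 5–16, 29, 30). The acid branch is 14 steps (17–30).

Step 6 (key step). The most likely failure is slow alkene insertion, because the tether closes a six-membered ring and the alkyne is disubstituted, so that decomplexation and intermolecular reactions compete. The second is incomplete facial control, because an allylic ether in an oxygen-containing ring is a weak director; C5 diastereomers would have to be separated at 11. The fallback attaches C10 after the annulation. It sets out from 4: acid-catalysed exchange with commercial 3,3-diethoxyprop-1-yne (PPTS, toluene, removal of ethanol) would give the terminal-alkyne bis-ether acetal F1. Terminal alkynes are the most reactive partners in the cobalt-mediated annulation, and the conditions of step 6 should give the C8-unsubstituted bicyclic enone F2. α-Iodination (I2, pyridine, CH2Cl2) would give the 8-iodo enone F3, and Stille coupling with Bu3SnCH2OH (Pd(PPh3)4, dioxane, 80 °C) the 8-hydroxymethyl enone F4. Silylation of F4 (TBSCl, imidazole) comes back to the route at 11.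

Step 11. The most likely failure is protonation of the samarium enolate on the face of the C8 alkoxide, giving the trans-fused C9 epimer, or β-elimination of the C8 alkoxide from the enolate. The fallback sets out from 16 and uses homolytic opening with trivalent titanium (Cp2TiCl from Cp2TiCl2 and Mn dust, 1,4-cyclohexadiene, THF). The C9–O bond breaks to the lactone-stabilised C9 radical, which should take a hydrogen atom on the face away from the bulky titanium alkoxide at C8. This gives 17 directly (no new compound, F0) and comes back at 17.

Step 15. The most likely failure is loss of the ketal or silyl ether to the Lewis-acidic titanium reagent, or incomplete conversion of the hindered α-acyloxy ketone. The fallback sets out from 20 and is a Peterson olefination: Me3SiCH2MgCl with CeCl3 (THF, −78 °C) adds to the ketone without enolising it and gives the β-hydroxysilane F5. Aqueous HF in MeCN then effects the elimination and removes the primary silyl ether in the same operation, coming back at 22.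

Step 26. The most likely failure is ruthenium-hydride isomerisation of the free allylic alcohol to an ethyl ketone, or slow closure at the hindered 1,1-disubstituted alkene with dimer formation. The fallback sets out from 35: acetylation (Ac2O, DMAP, CH2Cl2) gives the allylic acetate F6, ring closure with the same catalyst gives the acetoxy cycloheptene F7, and DBU eliminates acetic acid, coming back at 38.

Further compounds

F1 | step 6 | 3,3-bis{[(2S)-2-(4-methoxybenzyloxy)but-3-en-1-yl]oxy}prop-1-yne | C#CC(OC[C@@H](OCc1ccc(OC)cc1)C=C)OC[C@@H](OCc1ccc(OC)cc1)C=C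
F2 | step 6 | C8-unsubstituted bicyclic enone acetal (as 11 with H at C8) | COc1ccc(CO[C@@H]2CO[C@H](OC[C@@H](OCc4ccc(OC)cc4)C=C)C3=CC(=O)C[C@H]32)cc1
F3 | step 6 | 8-iodo bicyclic enone acetal | COc1ccc(CO[C@@H]2CO[C@H](OC[C@@H](OCc4ccc(OC)cc4)C=C)C3=C(I)C(=O)C[C@H]32)cc1
F4 | step 6 | 8-(hydroxymethyl) bicyclic enone acetal | COc1ccc(CO[C@@H]2CO[C@H](OC[C@@H](OCc4ccc(OC)cc4)C=C)C3=C(CO)C(=O)C[C@H]32)cc1
F0 | step 11 | none | none
F5 | step 15 | 4-hydroxy-4-[(trimethylsilyl)methyl] lactone (7,8-ketal, 10-OTBS; C4 either epimer) | C[Si](C)(C)CC1(O)COC(=O)[C@H]2[C@@]3(CO[Si](C)(C)C(C)(C)C)OC(C)(C)O[C@H]3C[C@H]21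
F6 | step 26 | tert-butyl 3-acetoxy-2-[all-cis-3-methyl-2-(3-methyl-2-methylidenebutyl)cyclopentyl]pent-4-enoate | C=C(C(C)C)C[C@@H]1[C@H](C)CC[C@@H]1C(C(OC(C)=O)C=C)C(=O)OC(C)(C)C
F7 | step 26 | tert-butyl (1'S,4'R,5'R)-9'-acetoxyguai-7'-en-14'-oate | CC(C)(C)OC(=O)C1C(OC(C)=O)C=C(C(C)C)C[C@@H]2[C@H](C)CC[C@H]12
A1 | alternative 1 | nardostachysin 7,8-acetonide (identical with 41) | C=C1COC(=O)[C@@H]2[C@H]1C[C@@H]3OC(C)(C)O[C@]23COC(=O)C1=CC=C(C(C)C)C[C@@H]2[C@H](C)CC[C@H]12
A2 | alternative 1 | 14'-norguaia-7',9'-dien-10'-yl trifluoromethanesulfonate (ring-fusion and methyl centres as in 39) | O=S(=O)(OC1=CC=C(C(C)C)C[C@@H]2[C@H](C)CC[C@H]12)C(F)(F)F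
A3 | alternative 1 | 14'-norguai-8'-en-10'-one (C7' unassigned; other centres as in 39) | O=C1C=CC(C(C)C)C[C@@H]2[C@H](C)CC[C@H]12
A4 | alternative 2 | iridoid triol lactone as its C10 tert-butyldimethylsilyl ether | C=C1COC(=O)[C@@H]2[C@H]1C[C@H](O)[C@@]2(O)CO[Si](C)(C)C(C)(C)C
A5 | alternative 2 | keto aldehyde: 4-methylidene δ-lactone with C9 bearing C(=O)CH2OTBS and C5 bearing CH2CHO (C9 labile) | C=C1COC(=O)C(C(=O)CO[Si](C)(C)C(C)(C)C)[C@H]1CC=O
A6 | alternative 3 | tert-butyl 8'-oxoguai-9'-en-14'-oate (C7' unassigned) | CC(C)(C)OC(=O)C1=CC(=O)C(C(C)C)C[C@@H]2[C@H](C)CC[C@H]12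
A7 | alternative 3 | cis-hydrindanone β-keto ester (six-membered ring C10', C8', C7', C6', C5', C1'; C7' and C10' unassigned) | CC(C)(C)OC(=O)C1C(=O)C(C(C)C)C[C@@H]2[C@H](C)CC[C@H]12
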